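**Plan** (flavanone numbering: O1, C2, C3, C4(=O), C4a, C5–C8, C8a; ring A = fused benzene, ring B = 2-aryl, ring C = pyranone)
- Retrosynthesis: cut the three O–MOM bonds last; add back the C2=C3 double bond (flavanone ⇒ flavone); then open ring C of the flavone at C4–C4a, C3–C4 and O1–C2, giving phenol 8, bromoalkyne 12 and CO.
- Forward: ring A is built first with both prenyl groups in place (Br/Li exchange at the future C8, OMOM-directed lithiation at the future C6); ring B enters as a bromoalkyne.
- Ring C is closed last in one pot: O1–C2 by phenol addition, C3–C4 by CO insertion, C4–C4a by C–H acylation.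
- Enabling feature: C4a–H is the only free C–H ortho to O1 on ring A (C8 is blocked by prenyl) and is para to O7, so an acylpalladium held cis to O1 across C2=C3 can close only there.
- Stereochemistry: C2 is set after ring closure by CuH/(S)-DTBM-SEGPHOS conjugate reduction of the flavone; only an acidic deprotection follows, so the base-labile centre is never exposed to base.

Key step: step 9

Assumption: CuH/(S)-DTBM-SEGPHOS is taken to deliver hydride to the face of C2 that gives the (2S) product; the sense would be fixed on a simple flavone and the (R)-ligand used if it is opposite.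

Step 1
Reactants: 1 2-bromobenzene-1,3-diol
Product: 2 2-bromo-3-[(triisopropylsilyl)oxy]phenol
Conditions: TIPSCl (1.0 equiv), imidazole, DMF, 0 °C to rt; 1 in excess (1.5 equiv), recovered
Reagents that add atoms: chlorotriisopropylsilane (TIPSCl), CC(C)[Si](Cl)(C(C)C)C(C)C
Why: Statistical monosilylation of a symmetric diol (silyl ether formation), in which the excess diol should hold back the bis-silyl ether; the bulky TIPS group later shields its side of the ring against lithiation.

Step 2
Reactants: 2 2-bromo-3-[(triisopropylsilyl)oxy]phenol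
Product: 3 [2-bromo-3-(methoxymethoxy)phenoxy]triisopropylsilane
Conditions: MOMCl, iPr2NEt, CH2Cl2, 0 °C to rt
Reagents that add atoms: chloromethyl methyl ether (MOMCl), COCCl
Why: O-alkylation of the phenol (MOM acetal formation) under amine base, which should not scramble the silyl ether, installs the only ortho-directing group of the ring and the O7 protecting group.

Step 3
Reactants: 3 [2-bromo-3-(methoxymethoxy)phenoxy]triisopropylsilane
Product: 5 [3-(methoxymethoxy)-2-(3-methylbut-2-en-1-yl)phenoxy]triisopropylsilane, via aryllithium 4 (not isolated)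
Conditions: n-BuLi, THF, −78 °C; CuBr·SMe2 (10 mol %), prenyl bromide, −78 to 0 °C
Reagents that add atoms: prenyl bromide (1-bromo-3-methylbut-2-ene), CC(C)=CCBr
Why: Bromine–lithium exchange places the metal regiospecifically between the two oxygens, and copper-catalysed SN2 alkylation with prenyl bromide should give the linear prenyl group, the low temperature keeping the silyl group from O-to-C migration (retro-Brook).

Step 4
Reactants: 5 [3-(methoxymethoxy)-2-(3-methylbut-2-en-1-yl)phenoxy]triisopropylsilane
Product: 7 [3-(methoxymethoxy)-2,4-bis(3-methylbut-2-en-1-yl)phenoxy]triisopropylsilane, via aryllithium 6 (not isolated)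
Conditions: n-BuLi, TMEDA, THF, −20 to 0 °C; CuBr·SMe2 (10 mol %), prenyl bromide, −78 °C to rt
Reagents that add atoms: prenyl bromide (1-bromo-3-methylbut-2-ene), CC(C)=CCBr
Why: Directed ortho-metalation, in which OMOM is the only directing group and its other ortho position is already occupied, should lithiate C4 alone (the OTIPS side is shielded), and prenylation follows as in step 3.

Step 5
Reactants: 7 [3-(methoxymethoxy)-2,4-bis(3-methylbut-2-en-1-yl)phenoxy]triisopropylsilane
Product: 8 3-(methoxymethoxy)-2,4-bis(3-methylbut-2-en-1-yl)phenol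
Conditions: TBAF, AcOH (1:1), THF, 0 °C
Reagents that add atoms: none
Why: Fluoride-induced desilylation, buffered with acetic acid, frees the O1 phenol while the MOM ether and both prenyl groups should be untouched.

Step 6
Reactants: 9 2,4-dihydroxybenzaldehyde
Product: 10 2,4-bis(methoxymethoxy)benzaldehyde
Conditions: MOMCl, K2CO3, acetone, reflux
Reagents that add atoms: chloromethyl methyl ether (MOMCl), COCCl
Why: Double O-alkylation of the phenols (MOM acetal formation), the heating being needed for the hydrogen-bonded 2-hydroxyl.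

Step 7
Reactants: 10 2,4-bis(methoxymethoxy)benzaldehyde
Product: 11 1-(2,2-dibromoethenyl)-2,4-bis(methoxymethoxy)benzene
Conditions: CBr4, PPh3, CH2Cl2, 0 °C
Reagents that add atoms: carbon tetrabromide, BrC(Br)(Br)Br
Why: Corey–Fuchs dibromo-olefination (Wittig-type reaction of the ylide Ph3P=CBr2 formed in the flask) adds the carbon that becomes C3.

Step 8
Reactants: 11 1-(2,2-dibromoethenyl)-2,4-bis(methoxymethoxy)benzene
Product: 12 1-(bromoethynyl)-2,4-bis(methoxymethoxy)benzene
Conditions: DBU, DMSO, 15 °C
Reagents that add atoms: none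
Why: Base-induced anti dehydrobromination of a 1,1-dibromoalkene is a known route to 1-bromoalkynes and avoids electrophilic bromine on the electron-rich ring.

Step 9
Reactants: 8 3-(methoxymethoxy)-2,4-bis(3-methylbut-2-en-1-yl)phenol; 12 1-(bromoethynyl)-2,4-bis(methoxymethoxy)benzene
Product: 14 2-[2,4-bis(methoxymethoxy)phenyl]-7-(methoxymethoxy)-6,8-bis(3-methylbut-2-en-1-yl)-4H-chromen-4-one, via (Z)-2-bromovinyl aryl ether 13 (not isolated)
Conditions: Cs2CO3 (1.5 equiv), DMF, 4 Å MS, 110 °C; then Pd(PCy3)2 (5 mol %), CsOPiv (30 mol %), CO (5 bar), 110 °C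
Reagents that add atoms: carbon monoxide, [C-]#[O+]
Why: Proposed new method: the phenoxide of 8 adds anti across bromoalkyne 12 at the aryl-bearing carbon (a known reaction type) to give the (Z)-2-bromovinyl ether 13 with Br cis to the aryloxy group; zerovalent palladium then inserts into the C–Br bond, CO inserts into the vinyl–Pd bond, the resulting (Z)-3-aryloxyacryloyl–palladium species palladates the one free C–H ortho to O1 of ring A by pivalate-assisted concerted metalation–deprotonation, and C–C reductive elimination forms the C4–C4a bond. The closest known reaction types are the palladium-catalysed cyclocarbonylation of ortho-halobiaryls to fluorenones and the CO-free palladium-catalysed C–H cyclisation of the same class of (Z)-2-bromovinyl aryl ethers to 2-arylbenzofurans. Ring C closes as a six-membered ring by reductive elimination from a seven-membered acyl(aryl)palladacycle, formally a 6-exo acylation of the arene. No stereocentre is formed; the Z geometry of 13, fixed by the anti addition, is what brings the acyl carbon within reach of C4a and keeps it trans to ring B. The step needs CO insertion to outrun direct C–H vinylation (which would give the benzofuran), which the CO pressure and the fast carbonylation of vinylpalladium species should secure, and it needs site selectivity, which is secured because C8 carries a prenyl group so that the electron-rich C4a–H (para to O7) is the only position within reach.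

Step 10
Reactants: 14 2-[2,4-bis(methoxymethoxy)phenyl]-7-(methoxymethoxy)-6,8-bis(3-methylbut-2-en-1-yl)-4H-chromen-4-one
Product: 16 (2S)-2-[2,4-bis(methoxymethoxy)phenyl]-7-(methoxymethoxy)-6,8-bis(3-methylbut-2-en-1-yl)-2,3-dihydro-4H-chromen-4-one, via silyl enol ether 15 (not isolated)
Conditions: Cu(OAc)2·H2O (5 mol %), (S)-DTBM-SEGPHOS (5.5 mol %), (EtO)2MeSiH, toluene, 0 °C to rt; then aq. citric acid, THF
Reagents that add atoms: none
Why: CuH-catalysed asymmetric conjugate reduction (1,4-hydrosilylation) of a chromone, in which the chiral bisphosphine–CuH complex selects the face of C2 and sets (2S), the product being held as silyl enol ether 15 so that neither reduction at C4 nor ring opening through a free enolate is expected before mild acid releases the ketone, while the isolated trisubstituted prenyl alkenes should not react.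

Step 11
Reactants: 16 (2S)-2-[2,4-bis(methoxymethoxy)phenyl]-7-(methoxymethoxy)-6,8-bis(3-methylbut-2-en-1-yl)-2,3-dihydro-4H-chromen-4-one
Product: 17 (2S)-2-(2,4-dihydroxyphenyl)-7-hydroxy-6,8-bis(3-methylbut-2-en-1-yl)-2,3-dihydro-4H-chromen-4-one
Conditions: 3 M aq. HCl, MeOH, 40 °C
Reagents that add atoms: none
Why: Acid-catalysed acetal exchange (MOM cleavage, giving dimethoxymethane) frees the three phenols without base, so the C2 centre, which racemises by retro-oxa-Michael ring opening under basic conditions, should be kept.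

**Compound list**
1 | 2-bromobenzene-1,3-diol | Oc1cccc(O)c1Br | starting material
2 | 2-bromo-3-[(triisopropylsilyl)oxy]phenol | Oc1cccc(O[Si](C(C)C)(C(C)C)C(C)C)c1Br | intermediate
3 | [2-bromo-3-(methoxymethoxy)phenoxy]triisopropylsilane | COCOc1cccc(O[Si](C(C)C)(C(C)C)C(C)C)c1Br | intermediate
4 | [2-(methoxymethoxy)-6-(triisopropylsilyloxy)phenyl]lithium | COCOc1cccc(O[Si](C(C)C)(C(C)C)C(C)C)c1[Li] | intermediate (not isolated)
5 | [3-(methoxymethoxy)-2-(3-methylbut-2-en-1-yl)phenoxy]triisopropylsilane | COCOc1cccc(O[Si](C(C)C)(C(C)C)C(C)C)c1CC=C(C)C | intermediate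
6 | [2-(methoxymethoxy)-3-(3-methylbut-2-en-1-yl)-4-(triisopropylsilyloxy)phenyl]lithium | COCOc1c([Li])ccc(O[Si](C(C)C)(C(C)C)C(C)C)c1CC=C(C)C | intermediate (not isolated)
7 | [3-(methoxymethoxy)-2,4-bis(3-methylbut-2-en-1-yl)phenoxy]triisopropylsilane | COCOc1c(CC=C(C)C)ccc(O[Si](C(C)C)(C(C)C)C(C)C)c1CC=C(C)C | intermediate
8 | 3-(methoxymethoxy)-2,4-bis(3-methylbut-2-en-1-yl)phenol | COCOc1c(CC=C(C)C)ccc(O)c1CC=C(C)C | intermediate
9 | 2,4-dihydroxybenzaldehyde | O=Cc1ccc(O)cc1O | starting material
10 | 2,4-bis(methoxymethoxy)benzaldehyde | COCOc1ccc(C=O)c(OCOC)c1 | intermediate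
11 | 1-(2,2-dibromoethenyl)-2,4-bis(methoxymethoxy)benzene | COCOc1ccc(C=C(Br)Br)c(OCOC)c1 | intermediate
12 | 1-(bromoethynyl)-2,4-bis(methoxymethoxy)benzene | COCOc1ccc(C#CBr)c(OCOC)c1 | intermediate
13 | 1-{[(Z)-2-bromo-1-[2,4-bis(methoxymethoxy)phenyl]ethenyl]oxy}-3-(methoxymethoxy)-2,4-bis(3-methylbut-2-en-1-yl)benzene | Br/C=C(\Oc1ccc(CC=C(C)C)c(OCOC)c1CC=C(C)C)c1ccc(OCOC)cc1OCOC | intermediate (not isolated)
14 | 2-[2,4-bis(methoxymethoxy)phenyl]-7-(methoxymethoxy)-6,8-bis(3-methylbut-2-en-1-yl)-4H-chromen-4-one | COCOc1ccc(C2=CC(=O)c3cc(CC=C(C)C)c(OCOC)c(CC=C(C)C)c3O2)c(OCOC)c1 | intermediate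
15 | {[(2S)-2-[2,4-bis(methoxymethoxy)phenyl]-7-(methoxymethoxy)-6,8-bis(3-methylbut-2-en-1-yl)-2H-chromen-4-yl]oxy}diethoxy(methyl)silane | CC(C)=CCc1cc2c(c(CC=C(C)C)c1OCOC)O[C@H](c1ccc(OCOC)cc1OCOC)C=C2O[Si](C)(OCC)OCC | intermediate (not isolated)
16 | (2S)-2-[2,4-bis(methoxymethoxy)phenyl]-7-(methoxymethoxy)-6,8-bis(3-methylbut-2-en-1-yl)-2,3-dihydro-4H-chromen-4-one | CC(C)=CCc1cc2c(c(CC=C(C)C)c1OCOC)O[C@H](c1ccc(OCOC)cc1OCOC)CC2=O | intermediate
17 | (2S)-2-(2,4-dihydroxyphenyl)-7-hydroxy-6,8-bis(3-methylbut-2-en-1-yl)-2,3-dihydro-4H-chromen-4-one | CC(C)=CCc1cc2c(c(CC=C(C)C)c1O)O[C@H](c1ccc(O)cc1O)CC2=O | target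

Total step count: 11. Longest linear sequence: 8 steps (steps 1 to 5, then 9, 10 and 11).

**Steps most likely to fail**

Step 9 (Proposed new method). What may go wrong: C–H vinylation of the vinylpalladium species before CO insertion (leading to a benzofuran), or capture of the acylpalladium by water or phenoxide before it can palladate C4a. Fallback, from 8 and 12, returning at 14: the base-mediated addition alone (K2CO3, DMF, 110 °C) would give 13, now isolated. Bromine–lithium exchange (t-BuLi, THF, −78 °C) would give the (Z)-vinyllithium F1, and CO2 would convert it into the (Z)-3-aryloxy-3-arylacrylic acid F2. Intramolecular Friedel–Crafts acylation through the mixed trifluoroacetic anhydride F3 (TFAA, CH2Cl2, 0 °C), the classical closure of 3-aryloxyacrylic acids to chromones, would then form the same C4–C4a bond and give flavone 14.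

Step 10. What may go wrong: poor facial selectivity or slow hydride transfer at the hindered, electron-rich C2 of the 2-arylchromone, or further reduction at C4. Fallback, from 14, returning at 16: non-selective conjugate reduction with LiBH(s-Bu)3 (THF, −78 °C, AcOH quench) would give the racemic flavanone F4. Kinetic resolution by asymmetric transfer hydrogenation (RuCl(p-cymene)[(R,R)-TsDPEN], HCO2H/Et3N, EtOAc, rt) should then reduce the (2R)-ketone to the cis-(2R,4R)-flavan-4-ol F5 and leave (2S)-16, which is separated by chromatography.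

Step 11. What may go wrong: acid-induced addition of the freed 7-hydroxyl to a flanking prenyl group (chroman formation), hydration of the prenyl alkenes, or loss of configuration by ionisation of the benzylic C2–O1 bond once the 2'- and 4'-hydroxyls are free. Fallback, from 16, returning at 17: TESOTf with 2,2'-bipyridyl (CH2Cl2, 0 °C) exchanges aryl MOM ethers for silyl ethers without protic acid and would give the tris(triethylsilyl) ether F6. Buffered fluoride (HF·pyridine, pyridine, THF, 0 °C) would then release 17.

**Further compounds**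
F1 | step 9 | [(Z)-2-[2,4-bis(methoxymethoxy)phenyl]-2-[3-(methoxymethoxy)-2,4-bis(3-methylbut-2-en-1-yl)phenoxy]ethenyl]lithium | [Li]/C=C(\Oc1ccc(CC=C(C)C)c(OCOC)c1CC=C(C)C)c1ccc(OCOC)cc1OCOC
F2 | step 9 | (Z)-3-[2,4-bis(methoxymethoxy)phenyl]-3-[3-(methoxymethoxy)-2,4-bis(3-methylbut-2-en-1-yl)phenoxy]prop-2-enoic acid | OC(=O)/C=C(\Oc1ccc(CC=C(C)C)c(OCOC)c1CC=C(C)C)c1ccc(OCOC)cc1OCOC
F3 | step 9 | mixed anhydride of F2 with trifluoroacetic acid | FC(F)(F)C(=O)OC(=O)/C=C(\Oc1ccc(CC=C(C)C)c(OCOC)c1CC=C(C)C)c1ccc(OCOC)cc1OCOC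
F4 | step 10 | racemic 2-[2,4-bis(methoxymethoxy)phenyl]-7-(methoxymethoxy)-6,8-bis(3-methylbut-2-en-1-yl)-2,3-dihydro-4H-chromen-4-one | CC(C)=CCc1cc2c(c(CC=C(C)C)c1OCOC)OC(c1ccc(OCOC)cc1OCOC)CC2=O
F5 | step 10 | (2R,4R)-2-[2,4-bis(methoxymethoxy)phenyl]-7-(methoxymethoxy)-6,8-bis(3-methylbut-2-en-1-yl)-3,4-dihydro-2H-chromen-4-ol | CC(C)=CCc1cc2c(c(CC=C(C)C)c1OCOC)O[C@@H](c1ccc(OCOC)cc1OCOC)C[C@H]2O
F6 | step 11 | (2S)-2-[2,4-bis(triethylsilyloxy)phenyl]-7-(triethylsilyloxy)-6,8-bis(3-methylbut-2-en-1-yl)-2,3-dihydro-4H-chromen-4-one | CC(C)=CCc1cc2c(c(CC=C(C)C)c1O[Si](CC)(CC)CC)O[C@H](c1ccc(O[Si](CC)(CC)CC)cc1O[Si](CC)(CC)CC)CC2=O
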